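The time of reading, 40 min, sets the choice for the next run: whether a flask of 0.10 M substrate with 2.9 µM free enzyme can stay at 30 °C for that whole time, or whether cooling it after 12 min costs target.

in all of them: free enzyme 2.9 µM

| run | substrate | temperature | remark | time |
|---|---|---|---|---|
| epsilon | 0.050 M | 8 °C | run made earlier |  |
| gamma | 0.20 M | 24 °C | run made earlier |  |
| south-west | 0.10 M | 30 °C |  | 40 min |
| east | 0.10 M | 0 °C |  | 40 min |
| west | 0.10 M |  | at 30 °C until 12 min, from then on at 0 °C | 40 min |

- epsilon (time / min: target / %, substrate / %): 40.0: 76.4, 25.4; 80.0: 98.4, 3.6; 120: 100.7, 0; 150: 100.7, 0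
- gamma (time / min: target / %, substrate / %): 12.0: 13.7, 85.9; 25.0: 30.7, 70.4; 40.0: 51.3, 50.5; 50.0: 65.0, 36.1

(readings scatter by 1 percentage point)

- the flask with the highest amount of target, in percent of the substrate charged ("all alike" if they lie within 1.5 percentage points) (south-west / east / west / all alike)
- final target, as a percentage of the substrate charged, in south-west
- final target, as a percentage of the substrate charged, in east
- final target, as a percentage of the substrate charged, in west

In the gamma run, target forms at 2.28 mM min⁻¹ over the first 12.0 min and at 2.74 mM min⁻¹ between 40.0 min and 50.0 min. That later stretch starts from 0.101 M substrate, close to the new charge. So the rate can be frozen, as in a zero-order course, while substrate is plentiful. The epsilon run averages 0.955 mM min⁻¹ over its first 40.0 min, while its substrate falls from 0.050 M to 0.0127 M, below the substrate of the gamma stretch, so the ratio of 2.87 between the two rates mixes substrate level with the step from 8 °C to 24 °C. Carrying that ratio per degree on to 30 °C, as a rough guess with the two unseparated, gives 4.07 mM min⁻¹, the flat rate r, meaning the steady rate of target formation at 30 °C while substrate is plentiful.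

At r, the charge would clear in 24.6 min, sooner than the reading, so south-west should be nearly finished by 40 min. West at r reaches 48.8% by the change, about half. At the epsilon average, taken from a bath at 8 °C, warmer than west's 0 °C, west's cold stretch adds 27 percentage points, which brings it to 75.5%, below south-west's near-complete yield. By this reckoning the flask stays warm throughout.

The forecast also chooses south-west, with 97% there, 37% in east and 66% in west. It reads the gamma run thus: “the rate rises slightly as substrate falls”.

The flasks give 98.7% in south-west, 32.6% in east and 67.6% in west, so south-west stands highest.

    substrate → decomposition product (k = 1.21 × 10⁻⁷ s⁻¹, Ea = 114 kJ mol⁻¹)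
    substrate + free enzyme → target + free enzyme, rate k2*[substrate]*[free enzyme]/(1 + ([substrate]/Km2) + ([substrate]/Ksi2)^2) (0.0559 M, 0.0726 M, k = 1030 M⁻¹ s⁻¹, Ea = 36.0 kJ mol⁻¹)
    free enzyme → unfolded enzyme (k = 8.41 × 10⁻⁶ s⁻¹, Ea = 267 kJ mol⁻¹)
    (constants at 30 °C)

Frozen at r, south-west would hold 81.4% target at 20.0 min; it holds 74.2%, with 25.8% substrate remaining, and 1.2% substrate remains at 40.0 min. The neighbouring flask is south-west read at 10 min, for which r gives 40.7% target. That flask holds 39.0% target and 61% substrate.

The earlier runs and the new flask come from a simulation for substances that don't exist; the scatter is artificial.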